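Both rings C are cut at O1–C2 and C4–C4a, twice and in one operation, back to two molecules of resorcinol (rings A) and one bis(arylmalondialdehyde) in which each C3 carries C2 and C4 as formyl groups (pyrylium oxidation level).
This works because ring A is a resorcinol: C4a is ortho to O1 and para to the 7-OH, so it is a carbon nucleophile next to an oxygen nucleophile, matched by the 1,3-dielectrophile C2/C4 on C3; the C2 axis through the diaryl ether oxygen lets both halves react together.
The bis(arylmalondialdehyde) comes from 4,4'-oxybis(2-methoxybenzaldehyde) (SNAr of two commercial benzaldehydes) by twofold ortho-lithiation/hydroxylation between OMe and OAr (the 3'-OH groups), benzylation, Wittig homologation and Vilsmeier–Haack formylation.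
After the key step, hydride addition gives a bis(isoflav-3-ene), iridium-catalysed asymmetric hydrogenation sets both C3 centres, and hydrogenolysis removes four benzyl ethers.
Ring order: rings B (bought) → diaryl ether → both rings C fused onto the incoming rings A in step 7 → saturation of rings C with control of C3.

Key step: step 7

Remark: both C3 centres are R (priority C2 > aryl > C4 > H), the molecule is C2-symmetric, and locants 2', 3', 4' denote ring B of each half; compounds 1, 2 and 13 are taken to be commercial.

Step 1
Reactants: 1 4-fluoro-2-methoxybenzaldehyde; 2 4-hydroxy-2-methoxybenzaldehyde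
Product: 3 4,4'-oxybis(2-methoxybenzaldehyde)
Conditions: K2CO3, DMF, 120 °C
Reagents that add atoms: none
Why: Nucleophilic aromatic substitution (addition–elimination), in which the phenoxide of 2 displaces the fluoride of 1 that is activated by the para formyl group, should give the symmetric diaryl ether.

Step 2
Reactants: 3 4,4'-oxybis(2-methoxybenzaldehyde)
Product: 4 4,4'-oxybis[1-(dimethoxymethyl)-2-methoxybenzene]
Conditions: HC(OMe)3, MeOH, TsOH (cat.), rt
Reagents that add atoms: trimethyl orthoformate COC(OC)OC; methanol CO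
Why: Acid-catalysed acetalisation, driven by the orthoformate as water scavenger, masks both aldehydes against the organolithium reagent of step 3.

Step 3
Reactants: 4 4,4'-oxybis[1-(dimethoxymethyl)-2-methoxybenzene]
Product: 8 4,4'-oxybis(3-hydroxy-2-methoxybenzaldehyde), via dilithio bis-acetal 5 (not isolated), via bis(dimethoxyboryl) bis-acetal 6 (not isolated), via bis-phenol bis-acetal 7 (not isolated)
Conditions: n-BuLi, TMEDA, THF, −20 → 0 °C; B(OMe)3, −78 °C → rt; H2O2 (aq), 0 °C; Na2SO3 (aq); 2 M HCl, THF, rt
Reagents that add atoms: hydrogen peroxide OO; water O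
Why: Directed ortho-metalation should occur at C3–H of each ring, which is flanked by the methoxy group and the diaryl ether oxygen (the 2,2'-positions of a diaryl ether, the usual sites of its dilithiation), and borylation, oxidative 1,2-shift of aryl from boron to oxygen and, once the peroxide is destroyed so that no Dakin oxidation can follow, acetal hydrolysis should give the bis-phenol dialdehyde.

Step 4
Reactants: 8 4,4'-oxybis(3-hydroxy-2-methoxybenzaldehyde)
Product: 9 4,4'-oxybis[3-(benzyloxy)-2-methoxybenzaldehyde]
Conditions: BnBr, K2CO3, DMF, 60 °C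
Reagents that add atoms: benzyl bromide BrCc1ccccc1
Why: Williamson etherification of the two phenols installs benzyl ethers that should survive base, the Vilsmeier reagent, anhydrous HCl and borohydride and leave only in step 10.

Step 5
Reactants: 9 4,4'-oxybis[3-(benzyloxy)-2-methoxybenzaldehyde]
Product: 10 4,4'-oxybis[3-(benzyloxy)-2-methoxy-1-(2-methoxyethenyl)benzene] (E/Z mixture)
Conditions: Ph3P(CH2OMe)Cl, KOtBu, THF, 0 °C → rt
Reagents that add atoms: (methoxymethyl)triphenylphosphonium chloride COC[P+](c1ccccc1)(c1ccccc1)c1ccccc1.[Cl-]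
Why: Wittig methoxymethylenation adds one carbon to each benzylic carbon (the future C3), and the alkene geometry is of no consequence because step 6 erases it.

Step 6
Reactants: 10 4,4'-oxybis[3-(benzyloxy)-2-methoxy-1-(2-methoxyethenyl)benzene]
Product: 12 2,2'-{oxybis[3-(benzyloxy)-2-methoxy-4,1-phenylene]}dipropanedial (bis-arylmalondialdehyde, present as the enol), via bis(methoxypropeniminium) salt 11 (not isolated)
Conditions: POCl3, DMF, 0 °C → rt; NaOH (aq), 70 °C; HCl (aq) to pH 3, 0 °C
Reagents that add atoms: N,N-dimethylformamide CN(C)C=O; water O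
Why: Vilsmeier–Haack formylation of an enol ether, in which the chloroiminium ion attacks the nucleophilic benzylic β-carbon, followed by alkaline hydrolysis of the 3-methoxypropeniminium salt and acidification, should release each arylmalondialdehyde as its stable enol.

Step 7
Reactants: 12 2,2'-{oxybis[3-(benzyloxy)-2-methoxy-4,1-phenylene]}dipropanedial; 13 resorcinol (benzene-1,3-diol)
Product: 15 3,3'-{oxybis[3-(benzyloxy)-2-methoxy-4,1-phenylene]}bis(7-hydroxychromenylium) dichloride, via bis(2H-chromen-2-ol) lactol 14 (not isolated)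
Conditions: 13 (2.2 equiv), HCl (g), AcOH–EtOAc, 0 °C → rt; Et2O
Reagents that add atoms: hydrogen chloride Cl
Why: HCl protonates each enolised malondialdehyde to a vinylogous carboxonium ion; the resorcinol carbon ortho to one OH and para to the other (the future C4a) attacks one formyl carbon (Friedel–Crafts hydroxyalkylation, C4–C4a bond), water is lost, the geometry around the resulting benzylic cation equilibrates, and the ortho OH adds to the second formyl carbon (O1–C2 bond) to give lactol 14, which ionises to the aromatic benzopyrylium ion of 15 (the two bonds may also form in the opposite order with the same outcome). The closest known reaction type is the Bülow-type benzopyrylium synthesis from resorcinol and a 1,3-dicarbonyl compound, of which the condensation of arylmalondialdehydes with resorcinol to isoflavylium salts is the direct model; here it runs twice on one C2-symmetric linchpin, so that four bonds and both rings C form in one operation. Each ring C closes by 6-exo-trig addition of the phenol oxygen to the formyl carbon, followed by dehydrative aromatisation. No stereocentre is created, because C3 becomes sp2; both C3 centres are set in step 9 by the catalyst. The step needs site selectivity on resorcinol, secured by the equivalence of its two productive carbons (either gives the 7-hydroxy pattern) and by the crowding of the carbon between the two hydroxyls, and it needs completion on both halves, which the stability of the hydroxy-substituted pyrylium ions and precipitation of the dichloride should drive; which formyl group reacts first does not matter because the two are equivalent in the enol. The benzyl ethers, the diaryl ether and the aryl methyl ethers should be inert to anhydrous HCl at room temperature, and the 2'-methoxy group keeps ring B from cyclising onto C4.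

Step 8
Reactants: 15 3,3'-{oxybis[3-(benzyloxy)-2-methoxy-4,1-phenylene]}bis(7-hydroxychromenylium) dichloride
Product: 17 3,3'-{oxybis[3-(benzyloxy)-2-methoxy-4,1-phenylene]}bis[7-(benzyloxy)-2H-chromene], via bis(7-hydroxy-2H-chromene) 16 (not isolated)
Conditions: NaBH4, THF–MeOH, −10 °C; solvent exchange; BnBr, K2CO3, DMF, rt
Reagents that add atoms: benzyl bromide BrCc1ccccc1
Why: Borohydride reduction of a benzopyrylium salt should add hydride to the unsubstituted oxocarbenium carbon C2 of each ring to give the 2H-chromene (isoflav-3-ene), and Williamson benzylation of the two 7-phenols in the same flask avoids handling the acid- and air-sensitive phenolic chromene and leaves no free OH for the hydrogenation.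

Step 9
Reactants: 17 3,3'-{oxybis[3-(benzyloxy)-2-methoxy-4,1-phenylene]}bis[7-(benzyloxy)-2H-chromene]
Product: 18 (3R,3'R)-3,3'-{oxybis[3-(benzyloxy)-2-methoxy-4,1-phenylene]}bis[7-(benzyloxy)-3,4-dihydro-2H-chromene]
Conditions: H2 (50 bar), [Ir(cod)(ThrePHOX)]BArF (2 mol % per alkene), CH2Cl2, rt
Reagents that add atoms: none
Why: Iridium-catalysed asymmetric hydrogenation of a trisubstituted aryl alkene without a coordinating group (a 3-aryl-2H-chromene) by a chiral phosphinite–oxazoline complex (cod = 1,5-cyclooctadiene, ThrePHOX = threonine-derived phosphinite–oxazoline, BArF = tetrakis[3,5-bis(trifluoromethyl)phenyl]borate) lets the ligand alone decide the face of each C3=C4 bond, the two remote alkenes react independently, and the ligand enantiomer used is the one that delivers hydrogen to the face giving 3R at both centres.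

Step 10
Reactants: 18 (3R,3'R)-3,3'-{oxybis[3-(benzyloxy)-2-methoxy-4,1-phenylene]}bis[7-(benzyloxy)-3,4-dihydro-2H-chromene]
Product: 19 6,6'-oxybis{3-[(3R)-7-hydroxy-3,4-dihydro-2H-chromen-3-yl]-2-methoxyphenol}
Conditions: H2 (1 atm), Pd/C, EtOAc–MeOH, rt
Reagents that add atoms: none
Why: Hydrogenolysis of the four aryl benzyl ethers should leave the chroman rings, the diaryl ether, the methyl ethers and the non-epimerisable C3 centres untouched.

Compound list
1 | 4-fluoro-2-methoxybenzaldehyde | COc1cc(F)ccc1C=O | starting material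
2 | 4-hydroxy-2-methoxybenzaldehyde | COc1cc(O)ccc1C=O | starting material
3 | 4,4'-oxybis(2-methoxybenzaldehyde) | O=Cc1ccc(Oc2ccc(C=O)c(OC)c2)cc1OC | intermediate
4 | 4,4'-oxybis[1-(dimethoxymethyl)-2-methoxybenzene] | COC(OC)c1ccc(Oc2ccc(C(OC)OC)c(OC)c2)cc1OC | intermediate
5 | 3,3'-dilithio-4,4'-oxybis[1-(dimethoxymethyl)-2-methoxybenzene] (not isolated) | COC(OC)c1ccc(Oc2ccc(C(OC)OC)c(OC)c2[Li])c([Li])c1OC | intermediate
6 | 3,3'-bis(dimethoxyboryl)-4,4'-oxybis[1-(dimethoxymethyl)-2-methoxybenzene] (not isolated) | COC(OC)c1ccc(Oc2ccc(C(OC)OC)c(OC)c2B(OC)OC)c(B(OC)OC)c1OC | intermediate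
7 | 6,6'-oxybis[3-(dimethoxymethyl)-2-methoxyphenol] (not isolated) | COC(OC)c1ccc(Oc2ccc(C(OC)OC)c(OC)c2O)c(O)c1OC | intermediate
8 | 4,4'-oxybis(3-hydroxy-2-methoxybenzaldehyde) | O=Cc1ccc(Oc2ccc(C=O)c(OC)c2O)c(O)c1OC | intermediate
9 | 4,4'-oxybis[3-(benzyloxy)-2-methoxybenzaldehyde] | O=Cc1ccc(Oc2ccc(C=O)c(OC)c2OCc3ccccc3)c(OCc4ccccc4)c1OC | intermediate
10 | 4,4'-oxybis[3-(benzyloxy)-2-methoxy-1-(2-methoxyethenyl)benzene], E/Z mixture | COC=Cc1ccc(Oc2ccc(C=COC)c(OC)c2OCc3ccccc3)c(OCc4ccccc4)c1OC | intermediate
11 | bis[2-aryl-3-methoxyprop-2-en-1-ylidene(dimethyl)iminium] bis(dichlorophosphate) of the diaryl ether core (not isolated) | COC=C(C=[N+](C)C)c1ccc(Oc2ccc(C(C=[N+](C)C)=COC)c(OC)c2OCc3ccccc3)c(OCc4ccccc4)c1OC.[O-]P(=O)(Cl)Cl.[O-]P(=O)(Cl)Cl | intermediate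
12 | 2,2'-{oxybis[3-(benzyloxy)-2-methoxy-4,1-phenylene]}dipropanedial | O=CC(C=O)c1ccc(Oc2ccc(C(C=O)C=O)c(OC)c2OCc3ccccc3)c(OCc4ccccc4)c1OC | intermediate
13 | resorcinol (benzene-1,3-diol) | Oc1cccc(O)c1 | starting material
14 | 3,3'-{oxybis[3-(benzyloxy)-2-methoxy-4,1-phenylene]}bis(2H-chromene-2,7-diol), C2 epimers (not isolated) | COc1c(C2=Cc3ccc(O)cc3OC2O)ccc(Oc4ccc(C5=Cc6ccc(O)cc6OC5O)c(OC)c4OCc7ccccc7)c1OCc8ccccc8 | intermediate
15 | 3,3'-{oxybis[3-(benzyloxy)-2-methoxy-4,1-phenylene]}bis(7-hydroxychromenylium) dichloride | COc1c(-c2cc3ccc(O)cc3[o+]c2)ccc(Oc4ccc(-c5cc6ccc(O)cc6[o+]c5)c(OC)c4OCc7ccccc7)c1OCc8ccccc8.[Cl-].[Cl-] | intermediate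
16 | 3,3'-{oxybis[3-(benzyloxy)-2-methoxy-4,1-phenylene]}bis(2H-chromen-7-ol) (not isolated) | COc1c(C2=Cc3ccc(O)cc3OC2)ccc(Oc4ccc(C5=Cc6ccc(O)cc6OC5)c(OC)c4OCc7ccccc7)c1OCc8ccccc8 | intermediate
17 | 3,3'-{oxybis[3-(benzyloxy)-2-methoxy-4,1-phenylene]}bis[7-(benzyloxy)-2H-chromene] | COc1c(C2=Cc3ccc(OCc4ccccc4)cc3OC2)ccc(Oc2ccc(C3=Cc4ccc(OCc5ccccc5)cc4OC3)c(OC)c2OCc2ccccc2)c1OCc1ccccc1 | intermediate
18 | (3R,3'R)-3,3'-{oxybis[3-(benzyloxy)-2-methoxy-4,1-phenylene]}bis[7-(benzyloxy)-3,4-dihydro-2H-chromene] | COc1c([C@@H]2COc3cc(OCc4ccccc4)ccc3C2)ccc(Oc2ccc([C@@H]3COc4cc(OCc5ccccc5)ccc4C3)c(OC)c2OCc2ccccc2)c1OCc1ccccc1 | intermediate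
19 | 6,6'-oxybis{3-[(3R)-7-hydroxy-3,4-dihydro-2H-chromen-3-yl]-2-methoxyphenol} | COc1c([C@@H]2COc3cc(O)ccc3C2)ccc(Oc2ccc([C@@H]3COc4cc(O)ccc4C3)c(OC)c2O)c1O | target

Total step count: 10. Longest linear sequence: 10 steps (1 or 2 → 19).

Steps most likely to fail

Step 9. Facial selectivity may be incomplete at one or both alkenes, because the 2'-methoxy group twists ring B out of the alkene plane. Since the two centres are set independently, any loss shows up as erosion into the meso diastereomer, which is hard to remove. Turnover may also be slow, or the acidic iridium hydride may isomerise the chromene. Fallback, from 17 to 19: give up catalyst control. Hydrogenation of 17 over Pd/C (alkene saturation and debenzylation in one operation, the classical reduction of isoflavenes to isoflavans) should give 6,6'-oxybis[3-(7-hydroxy-3,4-dihydro-2H-chromen-3-yl)-2-methoxyphenol] F1 as a mixture of the racemate and the meso form. The (3R,3'R) isomer is then separated by preparative chromatography on a chiral stationary phase, which re-enters the route at 19.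

Step 3. The second lithiation may stall through aggregation or precipitation of the monolithio species, lithiation may go to the other ortho position of the ether oxygen, or n-BuLi may attack an acetal. Fallback, from 1 to 9: hydroxylate before the ether is made, where the site is unambiguous. Compound 1 is converted into its dimethyl acetal 4-fluoro-1-(dimethoxymethyl)-2-methoxybenzene F2 (HC(OMe)3, MeOH, TsOH). Lithiation with n-BuLi at −78 °C should occur between fluorine and methoxy, and B(OMe)3, H2O2 and aqueous HCl should give 4-fluoro-3-hydroxy-2-methoxybenzaldehyde F3. Benzylation (BnBr, K2CO3) gives 3-(benzyloxy)-4-fluoro-2-methoxybenzaldehyde F4. One half of F4 is hydrolysed by SNAr with hydroxide (KOH, DMSO–H2O, 80 °C) to 3-(benzyloxy)-4-hydroxy-2-methoxybenzaldehyde F5. F5 and the other half of F4 are joined by SNAr (K2CO3, DMF, 120 °C) to give 9, where the route is re-entered.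

Step 7. The condensation may stop after one ring, resorcinol may react at the carbon between its hydroxyls or add a second time to C4 of a formed pyrylium ring, or prolonged exposure to the acid may cleave benzyl ethers. Fallback, from 10 to 15: change the bond set to C3–C4 and O1–C2. Hydrolysis of the enol ethers of 10 (aqueous HCl, THF) should give 2,2'-{oxybis[3-(benzyloxy)-2-methoxy-4,1-phenylene]}diacetaldehyde F6. F6 is condensed with 2,4-dihydroxybenzaldehyde (O=Cc1ccc(O)cc1O) in HCl/AcOH, the salicylaldehyde route to benzopyrylium salts (aldol condensation, then ring closure), to give the same salt 15.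

Further compounds
F1 | step 9 | 6,6'-oxybis[3-(7-hydroxy-3,4-dihydro-2H-chromen-3-yl)-2-methoxyphenol], racemate plus meso form | COc1c(C2COc3cc(O)ccc3C2)ccc(Oc2ccc(C3COc4cc(O)ccc4C3)c(OC)c2O)c1O
F2 | step 3 | 4-fluoro-1-(dimethoxymethyl)-2-methoxybenzene | COC(OC)c1ccc(F)cc1OC
F3 | step 3 | 4-fluoro-3-hydroxy-2-methoxybenzaldehyde | O=Cc1ccc(F)c(O)c1OC
F4 | step 3 | 3-(benzyloxy)-4-fluoro-2-methoxybenzaldehyde | O=Cc1ccc(F)c(OCc2ccccc2)c1OC
F5 | step 3 | 3-(benzyloxy)-4-hydroxy-2-methoxybenzaldehyde | O=Cc1ccc(O)c(OCc2ccccc2)c1OC
F6 | step 7 | 2,2'-{oxybis[3-(benzyloxy)-2-methoxy-4,1-phenylene]}diacetaldehyde | O=CCc1ccc(Oc2ccc(CC=O)c(OC)c2OCc3ccccc3)c(OCc4ccccc4)c1OC
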